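The target ring (C1 and C4 carry the tiglate oxygens, C2=C3 is the alkene with CH2OH on C3, C5 carries OAc, C6 isopropyl) is a cyclohex-2-ene-1,4-diol with trans C5/C6 substituents, the retron of a Diels–Alder reaction, so the ring is cut at C4–C5 and C1–C6. One catalytic asymmetric endo cycloaddition of (E)-4-methylpent-2-enal with a 1,4-dioxygenated diene forms both bonds and sets C4, C5 and C6. In the diene, C1 is an (E)-enol acetate and the C4 oxygen and the CH2OH oxygen are tied in a 4H-1,3-dioxin, whose locked enol ether steers the regiochemistry. Formyl is later exchanged for oxygen (Baeyer–Villiger) and C1 is inverted (Mitsunobu).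

Key step: step 3

Assumption: the AlBr3-activated oxazaborolidine is taken to follow the usual formyl C–H···O binding model; the catalyst enantiomer that delivers adduct 7 is fixed in a first screen.

Remark: in the acetonide-bridged intermediates 7 to 12 the benzodioxin locants 6, 5, 4a, 8a, 8 and 7 correspond to ring atoms C1, C2, C3, C4, C5 and C6.

Step 1
Reactants: 1 2,2-dimethyl-1,3-dioxan-5-one; 2 (triphenylphosphoranylidene)acetaldehyde
Product: 3 2-(2,2-dimethyl-1,3-dioxan-5-ylidene)acetaldehyde
Conditions: toluene, 70 °C (1 in slight excess)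
Reagents that add atoms: none
Why: Wittig olefination of the electrophilic, doubly α-oxygenated ketone with the stabilised formyl ylide should give the enal directly, and the symmetry of the ketone makes the alkene geometry irrelevant.

Step 2
Reactants: 3 2-(2,2-dimethyl-1,3-dioxan-5-ylidene)acetaldehyde; 4 acetic anhydride
Product: 5 (E)-2-(2,2-dimethyl-4H-1,3-dioxin-5-yl)ethenyl acetate
Conditions: Et3N, DMAP (cat.), CH2Cl2, 40 °C
Reagents that add atoms: none
Why: Vinylogous (γ) enolisation of the enal and O-acetylation of the dienolate (dienyl acetate formation) should move the double bond into the ring as a cyclic enol ether and give mainly the (E)-enol acetate from the s-trans enal, the two ring CH2 groups being equivalent and any (Z)-isomer being inert in step 3.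

Step 3
Reactants: 5 (E)-2-(2,2-dimethyl-4H-1,3-dioxin-5-yl)ethenyl acetate; 6 (E)-4-methylpent-2-enal
Product: 7 (6S,7R,8R,8aR)-8-formyl-2,2-dimethyl-7-(propan-2-yl)-6,7,8,8a-tetrahydro-4H-1,3-benzodioxin-6-yl acetate
Conditions: 3,3-diphenyl-1-(2-methylphenyl)tetrahydro-1H,3H-pyrrolo[1,2-c][1,3,2]oxazaborole (10 mol%, the enantiomer that gives the drawn configuration of 7) activated with AlBr3 (8 mol%), 5 (1.5 equiv), CH2Cl2, −78 → −40 °C
Reagents that add atoms: none
Why: The AlBr3-activated oxazaborolidine binds the formyl oxygen of 6 and lowers its LUMO, so that a concerted, asynchronous [4π+2π] cycloaddition with the electron-rich diene 5 should take place, the closest known reaction type being the chiral oxazaborolidinium-catalysed Diels–Alder reaction of α,β-unsaturated aldehydes with 1-oxygenated dienes. The cyclohexene ring closes by intermolecular cycloaddition, suprafacial on both partners, with C1–C6 bond formation running ahead of C4–C5. C5 and C6 become trans because the (E)-enal geometry is retained, the C1 and C4 oxygens become cis because both occupy outside positions of the diene (the C4 oxygen is locked there by the dioxin ring), the C5 formyl group becomes cis to the C4 oxygen through the endo transition state, and the absolute configuration is set by the catalyst, which covers the α-Re face of the bound enal. The regiochemistry needed (C4 to the α-carbon C5, C1 to the β-carbon C6) is secured by the ring enol-ether oxygen on C4, the strongest donor of the diene, which makes C1 the nucleophilic terminus and outweighs the enol acetate and the C3 alkyl group. Endo and facial selectivity rest on Lewis-acid activation at low temperature, which should also hold back hetero-Diels–Alder and Mukaiyama–Michael pathways of the enol ether.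

Step 4
Reactants: 7 (6S,7R,8R,8aR)-8-formyl-2,2-dimethyl-7-(propan-2-yl)-6,7,8,8a-tetrahydro-4H-1,3-benzodioxin-6-yl acetate
Product: 9 (6R,7S,8R,8aS)-2,2-dimethyl-7-(propan-2-yl)-6,7,8,8a-tetrahydro-4H-1,3-benzodioxine-6,8-diol, via C5 formate 8 (not isolated)
Conditions: mCPBA, CH2Cl2, 0 °C; then K2CO3, MeOH, 0 °C → rt
Reagents that add atoms: 3-chloroperoxybenzoic acid (mCPBA), OOC(=O)c1cccc(Cl)c1
Why: Baeyer–Villiger oxidation of the α-branched aldehyde (migration of the secondary carbon C5 with retention) should outpace epoxidation of the alkene flanked by three allylic oxygens, and base methanolysis in the same flask then removes the formate and the C1 acetate.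

Step 5
Reactants: 9 (6R,7S,8R,8aS)-2,2-dimethyl-7-(propan-2-yl)-6,7,8,8a-tetrahydro-4H-1,3-benzodioxine-6,8-diol; 10 (E)-2-methylbut-2-enoic acid (tiglic acid)
Product: 11 (6S,7R,8R,8aS)-8-hydroxy-2,2-dimethyl-7-(propan-2-yl)-6,7,8,8a-tetrahydro-4H-1,3-benzodioxin-6-yl (2E)-2-methylbut-2-enoate
Conditions: PPh3, DIAD, toluene, 0 °C → rt
Reagents that add atoms: none
Why: Mitsunobu esterification (SN2 displacement of the alkoxyphosphonium by tiglate) should engage only the allylic C1 hydroxyl, the C5 hydroxyl lying between two branched carbons, and inverts C1 so that its oxygen becomes cis to the C6 isopropyl group and trans to the C4 oxygen, as in the target.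

Step 6
Reactants: 11 (6S,7R,8R,8aS)-8-hydroxy-2,2-dimethyl-7-(propan-2-yl)-6,7,8,8a-tetrahydro-4H-1,3-benzodioxin-6-yl (2E)-2-methylbut-2-enoate; 4 acetic anhydride
Product: 12 (6S,7S,8R,8aS)-8-acetoxy-2,2-dimethyl-7-(propan-2-yl)-6,7,8,8a-tetrahydro-4H-1,3-benzodioxin-6-yl (2E)-2-methylbut-2-enoate
Conditions: DMAP, pyridine, CH2Cl2, rt
Reagents that add atoms: none
Why: DMAP-catalysed acetylation of the remaining hindered secondary alcohol installs the C5 acetate without touching a stereocentre.

Step 7
Reactants: 12 (6S,7S,8R,8aS)-8-acetoxy-2,2-dimethyl-7-(propan-2-yl)-6,7,8,8a-tetrahydro-4H-1,3-benzodioxin-6-yl (2E)-2-methylbut-2-enoate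
Product: 13 (1S,4S,5R,6S)-5-acetoxy-4-hydroxy-3-(hydroxymethyl)-6-(propan-2-yl)cyclohex-2-en-1-yl (2E)-2-methylbut-2-enoate
Conditions: AcOH/H2O/THF (3:1:1), 35 °C
Reagents that add atoms: none
Why: Mild aqueous-acid hydrolysis of the 1,3-dioxane acetonide should free the C4 and primary hydroxyls without ionising the allylic esters or moving the acetate.

Step 8
Reactants: 13 (1S,4S,5R,6S)-5-acetoxy-4-hydroxy-3-(hydroxymethyl)-6-(propan-2-yl)cyclohex-2-en-1-yl (2E)-2-methylbut-2-enoate; 14 (E)-2-methylbut-2-enoic anhydride (tiglic anhydride)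
Product: 17 (1S,4S,5R,6S)-5-acetoxy-3-(hydroxymethyl)-6-(propan-2-yl)cyclohex-2-ene-1,4-diyl bis[(2E)-2-methylbut-2-enoate], via primary triethylsilyl ether 15 (not isolated), via silyl ether bis-tiglate 16 (not isolated)
Conditions: Et3SiCl (1.05 equiv), imidazole, CH2Cl2, −78 → −30 °C; then 14, DMAP, Et3N, 0 °C → rt; then 1 M aq. HCl, THF, 0 °C → rt
Reagents that add atoms: chlorotriethylsilane, CC[Si](Cl)(CC)CC (adds the silyl group of 15 and 16 only; none of its atoms remain in 17)
Why: Transient silylation of the primary alcohol (steric selection), DMAP-catalysed acylation of the C4 hydroxyl with retention, and acid cleavage of the primary silyl ether in one flask should give the target.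

Compound list

1 | 2,2-dimethyl-1,3-dioxan-5-one | O=C1COC(C)(C)OC1 | starting material
2 | (triphenylphosphoranylidene)acetaldehyde | O=CC=P(c1ccccc1)(c1ccccc1)c1ccccc1 | starting material
3 | 2-(2,2-dimethyl-1,3-dioxan-5-ylidene)acetaldehyde | O=CC=C1COC(C)(C)OC1 | intermediate
4 | acetic anhydride | CC(=O)OC(C)=O | starting material
5 | (E)-2-(2,2-dimethyl-4H-1,3-dioxin-5-yl)ethenyl acetate | CC(=O)O/C=C/C1=COC(C)(C)OC1 | intermediate
6 | (E)-4-methylpent-2-enal | CC(C)/C=C/C=O | starting material
7 | (6S,7R,8R,8aR)-8-formyl-2,2-dimethyl-7-(propan-2-yl)-6,7,8,8a-tetrahydro-4H-1,3-benzodioxin-6-yl acetate (acetate, formyl and ring oxygen all cis, isopropyl trans) | CC(=O)O[C@@H]1C=C2COC(C)(C)O[C@@H]2[C@H](C=O)[C@H]1C(C)C | intermediate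
8 | (6R,7S,8R,8aS)-8-(formyloxy)-2,2-dimethyl-7-(propan-2-yl)-6,7,8,8a-tetrahydro-4H-1,3-benzodioxin-6-yl acetate | CC(=O)O[C@@H]1C=C2COC(C)(C)O[C@@H]2[C@H](OC=O)[C@H]1C(C)C | intermediate
9 | (6R,7S,8R,8aS)-2,2-dimethyl-7-(propan-2-yl)-6,7,8,8a-tetrahydro-4H-1,3-benzodioxine-6,8-diol | O[C@@H]1C=C2COC(C)(C)O[C@@H]2[C@H](O)[C@H]1C(C)C | intermediate
10 | (E)-2-methylbut-2-enoic acid (tiglic acid) | C/C=C(\C)C(=O)O | starting material
11 | (6S,7R,8R,8aS)-8-hydroxy-2,2-dimethyl-7-(propan-2-yl)-6,7,8,8a-tetrahydro-4H-1,3-benzodioxin-6-yl (2E)-2-methylbut-2-enoate | C/C=C(\C)C(=O)O[C@H]1C=C2COC(C)(C)O[C@@H]2[C@H](O)[C@H]1C(C)C | intermediate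
12 | (6S,7S,8R,8aS)-8-acetoxy-2,2-dimethyl-7-(propan-2-yl)-6,7,8,8a-tetrahydro-4H-1,3-benzodioxin-6-yl (2E)-2-methylbut-2-enoate | C/C=C(\C)C(=O)O[C@H]1C=C2COC(C)(C)O[C@@H]2[C@H](OC(C)=O)[C@H]1C(C)C | intermediate
13 | (1S,4S,5R,6S)-5-acetoxy-4-hydroxy-3-(hydroxymethyl)-6-(propan-2-yl)cyclohex-2-en-1-yl (2E)-2-methylbut-2-enoate | C/C=C(\C)C(=O)O[C@H]1C=C(CO)[C@H](O)[C@H](OC(C)=O)[C@H]1C(C)C | intermediate
14 | (E)-2-methylbut-2-enoic anhydride (tiglic anhydride) | C/C=C(\C)C(=O)OC(=O)/C(C)=C/C | starting material
15 | (1S,4S,5R,6S)-5-acetoxy-4-hydroxy-6-(propan-2-yl)-3-[(triethylsilyloxy)methyl]cyclohex-2-en-1-yl (2E)-2-methylbut-2-enoate | C/C=C(\C)C(=O)O[C@H]1C=C(CO[Si](CC)(CC)CC)[C@H](O)[C@H](OC(C)=O)[C@H]1C(C)C | intermediate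
16 | (1S,4S,5R,6S)-5-acetoxy-6-(propan-2-yl)-3-[(triethylsilyloxy)methyl]cyclohex-2-ene-1,4-diyl bis[(2E)-2-methylbut-2-enoate] | C/C=C(\C)C(=O)O[C@H]1C=C(CO[Si](CC)(CC)CC)[C@H](OC(=O)/C(C)=C/C)[C@H](OC(C)=O)[C@H]1C(C)C | intermediate
17 | (1S,4S,5R,6S)-5-acetoxy-3-(hydroxymethyl)-6-(propan-2-yl)cyclohex-2-ene-1,4-diyl bis[(2E)-2-methylbut-2-enoate] | C/C=C(\C)C(=O)O[C@H]1C=C(CO)[C@H](OC(=O)/C(C)=C/C)[C@H](OC(C)=O)[C@H]1C(C)C | target

Total step count: 8. Longest linear sequence: 8 steps (from 1 to 17).

Steps most likely to fail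

Step 3. What may go wrong: acid-triggered breakdown of the cyclic enol acetal of the diene before cycloaddition, or incomplete facial and endo control with the hindered β-isopropyl enal. The fallback replaces catalyst control by auxiliary control. Setting out from 3, the potassium dienolate (KN(SiMe3)2, THF, −78 °C) is O-acylated with (S)-2-methoxy-2-phenylacetyl chloride to give the dienyl (S)-O-methylmandelate F1. Cycloaddition with 6 under mild achiral promotion (ZnCl2, CH2Cl2, −20 °C) should give the endo adduct F2, the phenyl ring of the auxiliary covering one face of the diene; the auxiliary antipode is chosen accordingly and diastereomers can be separated. F2 is taken through the conditions of step 4 without isolating the formate F3. The methanolysis that removes the formate also removes the auxiliary, and the route is rejoined at 9.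

Step 4. What may go wrong: migration of hydride instead of C5, which gives the carboxylic acid, or competing epoxidation of the ring alkene. The fallback uses a ketone in place of the aldehyde. Setting out from 5, the cycloaddition of step 3 is run with commercial (E)-5-methylhex-3-en-2-one to give the methyl ketone F4, the catalyst antipode being assigned anew for the ketone. Baeyer–Villiger oxidation with Me3SiOOSiMe3, SnCl4 and trans-cyclohexane-1,2-diamine (CH2Cl2, 0 °C) spares alkenes, and the secondary carbon migrates in preference to methyl, so it should give the diacetate F5. K2CO3 in MeOH then cleaves both acetates and the route is rejoined at 9.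

Step 5. What may go wrong: slow displacement at the carbinol next to the isopropyl-bearing carbon, leading to elimination or to ester formation with retention. The fallback replaces SN2 inversion by oxidation and reduction. Setting out from 9, MnO2 (CH2Cl2, rt) should oxidise only the allylic hydroxyl, giving the enone F6. LiBH(s-Bu)3 (THF, −78 °C) should add hydride to the face opposite the adjacent isopropyl group and give the C1-epimeric diol F7. Carbodiimide esterification of the more accessible allylic hydroxyl with 10 (DCC, DMAP, CH2Cl2, −20 °C) then gives 11, where the route is rejoined.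

Further compounds
F1 | step 3 | (E)-2-(2,2-dimethyl-4H-1,3-dioxin-5-yl)ethenyl (S)-2-methoxy-2-phenylacetate | CO[C@@H](c1ccccc1)C(=O)O/C=C/C1=COC(C)(C)OC1
F2 | step 3 | cycloadduct 7 with the C1 acetate replaced by (S)-2-methoxy-2-phenylacetate | CO[C@@H](c1ccccc1)C(=O)O[C@@H]1C=C2COC(C)(C)O[C@@H]2[C@H](C=O)[C@H]1C(C)C
F3 | step 3 | C5 formate of F2 | CO[C@@H](c1ccccc1)C(=O)O[C@@H]1C=C2COC(C)(C)O[C@@H]2[C@H](OC=O)[C@H]1C(C)C
F4 | step 4 | C5 acetyl (methyl ketone) analogue of 7 | CC(=O)O[C@@H]1C=C2COC(C)(C)O[C@@H]2[C@H](C(C)=O)[C@H]1C(C)C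
F5 | step 4 | C1,C5 diacetate on the acetonide core | CC(=O)O[C@@H]1C=C2COC(C)(C)O[C@@H]2[C@H](OC(C)=O)[C@H]1C(C)C
F6 | step 5 | C1 ketone (enone) of 9 with free C5 hydroxyl | O=C1C=C2COC(C)(C)O[C@@H]2[C@H](O)[C@H]1C(C)C
F7 | step 5 | C1 epimer of diol 9 | O[C@H]1C=C2COC(C)(C)O[C@@H]2[C@H](O)[C@H]1C(C)C
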